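**Plan**

- Retrosynthesis: first the O8 isobutyrate and the O5 silyl ether are adjusted. Then C1–C2 and O10–C3 are cut together, which opens the ten-membered carbocycle and the bridging 3(2H)-furanone to a terminal alkyne on C4 and a 1,3-dioxolan-4-one holding C1/O10. Last, C6–C7 and the lactone C12–O6 bond are cut (Barbier union of an allyl bromide and an aldehyde).
- Enabling feature: the furanone carbonyl C1 sits on the oxygen-bearing quaternary C10, and C2=C3–O10 is the oxa-Michael adduct of an ynone. C1/O10 can therefore be stored as a dioxolanone (an acyl donor that unmasks the O10 alkoxide once C1–C2 has formed) and C2–C3 as an alkyne.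
- Forward: fragment A (C1, C7–C14, from (R)-citramalic acid) and fragment B (C2–C6, C15, from methyl (R)-glycerate acetonide) are joined at C6–C7 with closure of the methylene lactone. One anionic operation then closes the carbocycle and the furanone. PMB-to-isobutyrate exchange at O8 and desilylation at O5 finish the route.
- Stereochemistry: C10 and C5 come from the chiral pool, C8 from a ligand-controlled alkenylzinc addition, C6 and C7 from the Barbier step (Felkin–Anh at the aldehyde, syn addition, relay from C8).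

Key step: step 16

Remark: locants C1–C15 are germacranolide locants (C1 furanone carbonyl, C2=C3 furanone alkene, O bridge C3–O–C10, C4 with exocyclic C15, C5 carbinol, C6/C7 lactone fusion, C8 ester carbinol, C9 CH2, C10 quaternary carbon with C14 methyl, C11=C13/C12 methylene lactone).
Assumption: the SMILES is read as (5S,6R,7R,8R,10R) with a cis-fused lactone (H6 and H7 cis); both chiral starting materials are bought as the (R)-enantiomers.

**Route**

Step 1
Reactants: 1 (R)-citramalic acid [(2R)-2-hydroxy-2-methylbutanedioic acid]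
Product: 2 2-[(4R)-2,2,4-trimethyl-5-oxo-1,3-dioxolan-4-yl]acetic acid
Conditions: 2,2-dimethoxypropane, TsOH·H2O (cat.), 23 °C
Reagents that add atoms: 2,2-dimethoxypropane COC(C)(C)OC
Why: Acid-catalysed transacetalisation ties the α-hydroxy acid (C1 carboxyl and O10) into the five-membered 1,3-dioxolan-4-one in preference to the six-membered alternative, leaves the C8 carboxyl free and does not touch C10.

Step 2
Reactants: 2 2-[(4R)-2,2,4-trimethyl-5-oxo-1,3-dioxolan-4-yl]acetic acid
Product: 3 (5R)-5-(2-hydroxyethyl)-2,2,5-trimethyl-1,3-dioxolan-4-one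
Conditions: BH3·SMe2, THF, 0 → 23 °C; MeOH quench; used crude
Reagents that add atoms: none
Why: Chemoselective borane reduction of the free carboxylic acid in the presence of the lactone-type dioxolanone should give the primary alcohol, which is carried on at once because acid or base would let it open the dioxolanone.

Step 3
Reactants: 3 (5R)-5-(2-hydroxyethyl)-2,2,5-trimethyl-1,3-dioxolan-4-one
Product: 4 2-[(4R)-2,2,4-trimethyl-5-oxo-1,3-dioxolan-4-yl]acetaldehyde
Conditions: Dess–Martin periodinane, NaHCO3, CH2Cl2, 0 → 23 °C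
Reagents that add atoms: none
Why: Dess–Martin oxidation under buffered, non-basic conditions should give the C8 aldehyde without translactonisation.

Step 4
Reactants: 4 2-[(4R)-2,2,4-trimethyl-5-oxo-1,3-dioxolan-4-yl]acetaldehyde; 5 1-hexyne
Product: 6 (5R)-5-[(2R,3E)-2-hydroxyoct-3-en-1-yl]-2,2,5-trimethyl-1,3-dioxolan-4-one
Conditions: 5, (c-C6H11)2BH, toluene, 0 → 23 °C; Et2Zn, (−)-MIB (5 mol %), −78 °C; then 4, −20 °C; NH4Cl (aq), −20 °C
Reagents that add atoms: none
Why: Oppolzer-type catalytic asymmetric alkenylzinc addition (alkyne hydroboration, boron-to-zinc exchange, amino alcohol ligand) should deliver the alkenyl group to the Si face of the aldehyde and so set C8 as R (the enantiomeric ligand is available should the sense need reversing), while zinc reagents leave the dioxolanone alone and the zinc alkoxide is quenched cold before it can translactonise.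

Step 5
Reactants: 6 (5R)-5-[(2R,3E)-2-hydroxyoct-3-en-1-yl]-2,2,5-trimethyl-1,3-dioxolan-4-one
Product: 7 (5R)-5-[(2R,3E)-2-[(4-methoxybenzyl)oxy]oct-3-en-1-yl]-2,2,5-trimethyl-1,3-dioxolan-4-one
Conditions: 2-[(4-methoxybenzyl)oxy]-4-methylquinoline, MeOTf, MgO, PhCF3, 0 → 23 °C
Reagents that add atoms: 2-[(4-methoxybenzyl)oxy]-4-methylquinoline COc1ccc(COc2cc(C)c3ccccc3n2)cc1
Why: Dudley-type transfer of the 4-methoxybenzyl group from the N-methylated quinolinium ether under MgO-buffered neutral conditions should protect O8 without the acid or base that would let the free C8 hydroxyl open the dioxolanone.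

Step 6
Reactants: 7 (5R)-5-[(2R,3E)-2-[(4-methoxybenzyl)oxy]oct-3-en-1-yl]-2,2,5-trimethyl-1,3-dioxolan-4-one
Product: 8 (2R)-2-[(4-methoxybenzyl)oxy]-3-[(4R)-2,2,4-trimethyl-5-oxo-1,3-dioxolan-4-yl]propanal
Conditions: O3, CH2Cl2, −78 °C (stopped at first blue colour); PPh3, −78 → 23 °C
Reagents that add atoms: ozone [O-][O+]=O
Why: Ozonolysis with reductive work-up cleaves the disubstituted alkene far faster than ozone attacks the anisyl ring and should give the α-alkoxy aldehyde (C7) with C8 intact.

Step 7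
Reactants: 8 (2R)-2-[(4-methoxybenzyl)oxy]-3-[(4R)-2,2,4-trimethyl-5-oxo-1,3-dioxolan-4-yl]propanal; 9 methyl acrylate
Product: 10 methyl (4R)-3-hydroxy-4-[(4-methoxybenzyl)oxy]-2-methylidene-5-[(4R)-2,2,4-trimethyl-5-oxo-1,3-dioxolan-4-yl]pentanoate (both C3 epimers)
Conditions: 9 (excess, neat), DABCO (0.5 equiv), 23 °C
Reagents that add atoms: none
Why: Morita–Baylis–Hillman reaction of the inductively activated α-alkoxy aldehyde attaches C11–C13 of the future methylene lactone, and the configuration of the new carbinol is irrelevant because step 8 erases it.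

Step 8
Reactants: 10 methyl (4R)-3-hydroxy-4-[(4-methoxybenzyl)oxy]-2-methylidene-5-[(4R)-2,2,4-trimethyl-5-oxo-1,3-dioxolan-4-yl]pentanoate
Product: 11 methyl (2Z,4R)-2-(bromomethyl)-4-[(4-methoxybenzyl)oxy]-5-[(4R)-2,2,4-trimethyl-5-oxo-1,3-dioxolan-4-yl]pent-2-enoate
Conditions: NBS, Me2S, CH2Cl2, 0 → 23 °C
Reagents that add atoms: N-bromosuccinimide O=C1CCC(=O)N1Br
Why: Corey–Kim-type activation of the allylic alcohol followed by SN2′ displacement by bromide should give the thermodynamically preferred (Z)-2-(bromomethyl)enoate, in which C8 is cis to CH2Br.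

Step 9
Reactants: 12 methyl (4R)-2,2-dimethyl-1,3-dioxolane-4-carboxylate
Product: 13 (4R)-N-methoxy-N,2,2-trimethyl-1,3-dioxolane-4-carboxamide
Conditions: MeNH(OMe)·HCl, iPrMgCl, THF, −20 → 0 °C
Reagents that add atoms: N,O-dimethylhydroxylamine hydrochloride CNOC.Cl
Why: Weinreb amide formation from the ester with the chloromagnesium amide at low temperature should proceed without epimerisation of the α-alkoxy centre (C5).

Step 10
Reactants: 13 (4R)-N-methoxy-N,2,2-trimethyl-1,3-dioxolane-4-carboxamide; 14 lithium (trimethylsilyl)acetylide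
Product: 15 1-[(4R)-2,2-dimethyl-1,3-dioxolan-4-yl]-3-(trimethylsilyl)prop-2-yn-1-one
Conditions: 14 (0.5 M in THF), THF, −78 → −20 °C; NH4Cl (aq)
Reagents that add atoms: none
Why: Acetylide addition to the Weinreb amide stops at the chelated tetrahedral intermediate and should give the ynone (C2–C4) on work-up.

Step 11
Reactants: 15 1-[(4R)-2,2-dimethyl-1,3-dioxolan-4-yl]-3-(trimethylsilyl)prop-2-yn-1-one; 16 methyltriphenylphosphonium bromide
Product: 17 (4S)-2,2-dimethyl-4-[4-(trimethylsilyl)but-1-en-3-yn-2-yl]-1,3-dioxolane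
Conditions: 16, KN(SiMe3)2, THF, 0 °C; then 15, −78 → 0 °C
Reagents that add atoms: none
Why: Wittig methylenation of the ynone carbonyl (the silyl group blocks conjugate attack) installs the exocyclic C4=C15 methylene and is run cold so that the adjacent C5 centre does not epimerise.

Step 12
Reactants: 17 (4S)-2,2-dimethyl-4-[4-(trimethylsilyl)but-1-en-3-yn-2-yl]-1,3-dioxolane
Product: 19 (2S)-3-methylidenepent-4-yne-1,2-diol, via terminal alkyne acetonide 18 (not isolated)
Conditions: K2CO3 (cat.), MeOH, 23 °C; then HCl in MeOH to pH 1, 23 °C; solid NaHCO3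
Reagents that add atoms: none
Why: Carbonate-catalysed methanolysis of the alkynyl C–Si bond followed by acid-catalysed transacetalisation of the acetonide in the same methanol solution should give the diol without touching C5.

Step 13
Reactants: 19 (2S)-3-methylidenepent-4-yne-1,2-diol
Product: 20 (2S)-1,2-bis(triethylsilyloxy)-3-methylidenepent-4-yne
Conditions: TESCl, imidazole, DMF, 0 → 23 °C
Reagents that add atoms: chlorotriethylsilane CC[Si](Cl)(CC)CC
Why: Standard silylation of both hydroxyls (silyl chloride with imidazole), in which the C5 centre is not involved.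

Step 14
Reactants: 20 (2S)-1,2-bis(triethylsilyloxy)-3-methylidenepent-4-yne
Product: 21 (2S)-3-methylidene-2-(triethylsilyloxy)pent-4-ynal
Conditions: (COCl)2, DMSO, CH2Cl2, −78 → −40 °C; Et3N, −78 → −30 °C; cold pH 7 work-up; used crude
Reagents that add atoms: none
Why: Swern conditions oxidise primary triethylsilyl ethers directly to aldehydes (the activated sulfoxide cleaves the less hindered Si–O bond) while the secondary silyl ether at C5 stays, and amine addition and work-up are kept cold so that the α-silyloxy β,γ-unsaturated aldehyde does not enolise.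

Step 15
Reactants: 11 methyl (2Z,4R)-2-(bromomethyl)-4-[(4-methoxybenzyl)oxy]-5-[(4R)-2,2,4-trimethyl-5-oxo-1,3-dioxolan-4-yl]pent-2-enoate; 21 (2S)-3-methylidene-2-(triethylsilyloxy)pent-4-ynal
Product: 23 (4R,5R)-4-{(1R)-1-[(4-methoxybenzyl)oxy]-2-[(4R)-2,2,4-trimethyl-5-oxo-1,3-dioxolan-4-yl]ethyl}-3-methylidene-5-[(1S)-2-methylidene-1-(triethylsilyloxy)but-3-yn-1-yl]dihydrofuran-2(3H)-one, via syn hydroxy ester 22 (not isolated)
Conditions: In powder, THF–H2O (3:1), 23 °C; then PPTS (cat.), CH2Cl2, 23 °C
Reagents that add atoms: none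
Why: In this indium-mediated Barbier allylation the (Z)-configured 2-(methoxycarbonyl)allylindium should react through a chair-like transition state to give the 6,7-syn adduct, polar Felkin–Anh attack on the α-silyloxy aldehyde sets C6 anti to the C5 oxygen, attack anti to the C9 branch in the A(1,3)-minimised conformer relays C8 to C7, and the syn γ-hydroxy ester then closes to the cis-fused α-methylene lactone under PPTS.

Step 16
Reactants: 23 (4R,5R)-4-{(1R)-1-[(4-methoxybenzyl)oxy]-2-[(4R)-2,2,4-trimethyl-5-oxo-1,3-dioxolan-4-yl]ethyl}-3-methylidene-5-[(1S)-2-methylidene-1-(triethylsilyloxy)but-3-yn-1-yl]dihydrofuran-2(3H)-one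
Product: 26 (5S,6R,7R,8R,10R)-3,10-epoxy-8-[(4-methoxybenzyl)oxy]-1-oxo-5-(triethylsilyloxy)germacra-2,4(15),11(13)-trien-12,6-olide, via lithium hemiketal alkoxide 24 (not isolated), via lithium oxido ynone 25 (not isolated)
Conditions: LiN(SiMe3)2 (1.05 equiv, added over 1 h), THF (0.002 M), −78 °C; warm to −20 °C; AcOH, −20 °C
Reagents that add atoms: none
Why: Proposed new method: LiN(SiMe3)2 removes the acetylenic proton (the fastest acid present), the lithium acetylide adds to the acetal-activated C1 carbonyl of the dioxolanone (10-exo-trig closure of the carbocycle), the hemiketal alkoxide 24 opens and loses acetone to give the ynone with a free O10 alkoxide 25, and this alkoxide adds to C3 of the bent ynone (5-endo-dig oxa-Michael) so that protonation at C2 gives the bridged 3(2H)-furanone. The closest known reactions are intramolecular acetylide–carbonyl additions that close ten-membered rings, the addition of organolithiums to 1,3-dioxolan-4-ones to give α-hydroxy ketones, and the base-mediated cyclisation of α′-hydroxy ynones to 3(2H)-furanones; their combination in one anionic operation is what is new. No stereocentre is formed (C1 becomes trigonal, the C2=C3 geometry is fixed by the five-membered ring) and C10, the only centre at the reacting sites, is quaternary and cannot epimerise. The step needs ring closure in preference to oligomerisation (secured by high dilution and by the cis-fused lactone that turns the chain), attack at C1 and not at the lactone carbonyl (the latter would demand a seven- or eight-membered cycloalkyne), and survival of the α-methylene lactone (one equivalent of a non-nucleophilic amide that the alkyne consumes at −78 °C, then a cold acidic quench). Release of the cyclodecynone strain in the oxa-Michael step should drive the sequence forward.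

Step 17
Reactants: 26 (5S,6R,7R,8R,10R)-3,10-epoxy-8-[(4-methoxybenzyl)oxy]-1-oxo-5-(triethylsilyloxy)germacra-2,4(15),11(13)-trien-12,6-olide
Product: 27 (5S,6R,7R,8R,10R)-3,10-epoxy-8-hydroxy-1-oxo-5-(triethylsilyloxy)germacra-2,4(15),11(13)-trien-12,6-olide
Conditions: DDQ, CH2Cl2–pH 7 buffer (10:1), 0 °C
Reagents that add atoms: none
Why: Oxidative cleavage of the 4-methoxybenzyl ether with DDQ (benzylic hydride abstraction, hydrolysis of the oxocarbenium ion) should free O8 selectively, since the silyl ether, the vinylogous ester and the methylene lactone are inert under buffered conditions.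

Step 18
Reactants: 27 (5S,6R,7R,8R,10R)-3,10-epoxy-8-hydroxy-1-oxo-5-(triethylsilyloxy)germacra-2,4(15),11(13)-trien-12,6-olide; 28 isobutyric anhydride
Product: 29 (5S,6R,7R,8R,10R)-3,10-epoxy-8-(isobutyryloxy)-1-oxo-5-(triethylsilyloxy)germacra-2,4(15),11(13)-trien-12,6-olide
Conditions: 28, DMAP (cat.), iPr2NEt, CH2Cl2, 0 → 23 °C
Reagents that add atoms: none
Why: DMAP-catalysed acylation of the only free hydroxyl (O8) installs the isobutyrate with retention at C8, because the C8–O bond is not broken.

Step 19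
Reactants: 29 (5S,6R,7R,8R,10R)-3,10-epoxy-8-(isobutyryloxy)-1-oxo-5-(triethylsilyloxy)germacra-2,4(15),11(13)-trien-12,6-olide
Product: 30 (5S,6R,7R,8R,10R)-3,10-epoxy-5-hydroxy-8-(isobutyryloxy)-1-oxogermacra-2,4(15),11(13)-trien-12,6-olide (CNP0384113.1)
Conditions: HF·pyridine, pyridine, THF, 0 → 23 °C
Reagents that add atoms: none
Why: Fluoride-mediated desilylation with buffered HF·pyridine should cleave the triethylsilyl ether at O5 without touching the esters or the conjugate acceptors and give the target.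

**Compound list**

1 | (R)-citramalic acid | OC(=O)C[C@@](C(=O)O)(C)O | starting material
2 | 2-[(4R)-2,2,4-trimethyl-5-oxo-1,3-dioxolan-4-yl]acetic acid | OC(=O)C[C@@]1(C)OC(C)(C)OC1=O | intermediate
3 | (5R)-5-(2-hydroxyethyl)-2,2,5-trimethyl-1,3-dioxolan-4-one | OCC[C@@]1(C)OC(C)(C)OC1=O | intermediate
4 | 2-[(4R)-2,2,4-trimethyl-5-oxo-1,3-dioxolan-4-yl]acetaldehyde | O=CC[C@@]1(C)OC(C)(C)OC1=O | intermediate
5 | 1-hexyne | CCCCC#C | starting material
6 | (5R)-5-[(2R,3E)-2-hydroxyoct-3-en-1-yl]-2,2,5-trimethyl-1,3-dioxolan-4-one | CCCC/C=C/[C@H](O)C[C@@]1(C)OC(C)(C)OC1=O | intermediate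
7 | (5R)-5-[(2R,3E)-2-[(4-methoxybenzyl)oxy]oct-3-en-1-yl]-2,2,5-trimethyl-1,3-dioxolan-4-one | CCCC/C=C/[C@H](OCc1ccc(OC)cc1)C[C@@]1(C)OC(C)(C)OC1=O | intermediate
8 | (2R)-2-[(4-methoxybenzyl)oxy]-3-[(4R)-2,2,4-trimethyl-5-oxo-1,3-dioxolan-4-yl]propanal | O=C[C@H](OCc1ccc(OC)cc1)C[C@@]1(C)OC(C)(C)OC1=O | intermediate
9 | methyl acrylate | C=CC(=O)OC | starting material
10 | methyl (4R)-3-hydroxy-4-[(4-methoxybenzyl)oxy]-2-methylidene-5-[(4R)-2,2,4-trimethyl-5-oxo-1,3-dioxolan-4-yl]pentanoate | C=C(C(=O)OC)C(O)[C@H](OCc1ccc(OC)cc1)C[C@@]1(C)OC(C)(C)OC1=O | intermediate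
11 | methyl (2Z,4R)-2-(bromomethyl)-4-[(4-methoxybenzyl)oxy]-5-[(4R)-2,2,4-trimethyl-5-oxo-1,3-dioxolan-4-yl]pent-2-enoate | COC(=O)/C(CBr)=C/[C@H](OCc1ccc(OC)cc1)C[C@@]1(C)OC(C)(C)OC1=O | intermediate
12 | methyl (4R)-2,2-dimethyl-1,3-dioxolane-4-carboxylate | COC(=O)[C@H]1COC(C)(C)O1 | starting material
13 | (4R)-N-methoxy-N,2,2-trimethyl-1,3-dioxolane-4-carboxamide | CON(C)C(=O)[C@H]1COC(C)(C)O1 | intermediate
14 | lithium (trimethylsilyl)acetylide | [Li+].[C-]#C[Si](C)(C)C | starting material
15 | 1-[(4R)-2,2-dimethyl-1,3-dioxolan-4-yl]-3-(trimethylsilyl)prop-2-yn-1-one | C[Si](C)(C)C#CC(=O)[C@H]1COC(C)(C)O1 | intermediate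
16 | methyltriphenylphosphonium bromide | C[P+](c1ccccc1)(c1ccccc1)c1ccccc1.[Br-] | starting material
17 | (4S)-2,2-dimethyl-4-[4-(trimethylsilyl)but-1-en-3-yn-2-yl]-1,3-dioxolane | C[Si](C)(C)C#CC(=C)[C@H]1COC(C)(C)O1 | intermediate
18 | (4S)-4-(but-1-en-3-yn-2-yl)-2,2-dimethyl-1,3-dioxolane | C#CC(=C)[C@H]1COC(C)(C)O1 | intermediate
19 | (2S)-3-methylidenepent-4-yne-1,2-diol | C#CC(=C)[C@@H](CO)O | intermediate
20 | (2S)-1,2-bis(triethylsilyloxy)-3-methylidenepent-4-yne | C#CC(=C)[C@@H](CO[Si](CC)(CC)CC)O[Si](CC)(CC)CC | intermediate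
21 | (2S)-3-methylidene-2-(triethylsilyloxy)pent-4-ynal | C#CC(=C)[C@@H](C=O)O[Si](CC)(CC)CC | intermediate
22 | methyl (3S,4R,5S)-4-hydroxy-3-{(1R)-1-[(4-methoxybenzyl)oxy]-2-[(4R)-2,2,4-trimethyl-5-oxo-1,3-dioxolan-4-yl]ethyl}-2,6-dimethylidene-5-(triethylsilyloxy)oct-7-ynoate | C=C(C(=O)OC)[C@@H]([C@@H](O)[C@@H](O[Si](CC)(CC)CC)C(=C)C#C)[C@H](OCc1ccc(OC)cc1)C[C@@]1(C)OC(C)(C)OC1=O | intermediate
23 | (4R,5R)-4-{(1R)-1-[(4-methoxybenzyl)oxy]-2-[(4R)-2,2,4-trimethyl-5-oxo-1,3-dioxolan-4-yl]ethyl}-3-methylidene-5-[(1S)-2-methylidene-1-(triethylsilyloxy)but-3-yn-1-yl]dihydrofuran-2(3H)-one | C=C1C(=O)O[C@@H]([C@@H](O[Si](CC)(CC)CC)C(=C)C#C)[C@H]1[C@H](OCc1ccc(OC)cc1)C[C@@]1(C)OC(C)(C)OC1=O | intermediate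
24 | lithium salt of the C1 hemiketal of the ten-membered cycloalkyne (C1 carries O−, the alkynyl carbon C2 and the intact 2,2-dimethyl-1,3-dioxolane ring shared with C10) | [Li+].C=C1C(=O)O[C@@H]2[C@H]1[C@H](OCc1ccc(OC)cc1)C[C@@]1(C)OC(C)(C)OC1([O-])C#CC(=C)[C@@H]2O[Si](CC)(CC)CC | intermediate
25 | lithium (5S,6R,7R,8R,10R)-8-[(4-methoxybenzyl)oxy]-1-oxo-5-(triethylsilyloxy)germacra-4(15),11(13)-dien-2-yn-12,6-olid-10-olate | [Li+].C=C1C(=O)O[C@@H]2[C@H]1[C@H](OCc1ccc(OC)cc1)C[C@@](C)([O-])C(=O)C#CC(=C)[C@@H]2O[Si](CC)(CC)CC | intermediate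
26 | (5S,6R,7R,8R,10R)-3,10-epoxy-8-[(4-methoxybenzyl)oxy]-1-oxo-5-(triethylsilyloxy)germacra-2,4(15),11(13)-trien-12,6-olide | C=C1C(=O)O[C@@H]2[C@H]1[C@H](OCc1ccc(OC)cc1)C[C@@]1(C)OC(=CC1=O)C(=C)[C@@H]2O[Si](CC)(CC)CC | intermediate
27 | (5S,6R,7R,8R,10R)-3,10-epoxy-8-hydroxy-1-oxo-5-(triethylsilyloxy)germacra-2,4(15),11(13)-trien-12,6-olide | C=C1C(=O)O[C@@H]2[C@H]1[C@H](O)C[C@@]1(C)OC(=CC1=O)C(=C)[C@@H]2O[Si](CC)(CC)CC | intermediate
28 | isobutyric anhydride | CC(C)C(=O)OC(=O)C(C)C | starting material
29 | (5S,6R,7R,8R,10R)-3,10-epoxy-8-(isobutyryloxy)-1-oxo-5-(triethylsilyloxy)germacra-2,4(15),11(13)-trien-12,6-olide | C=C1C(=O)O[C@@H]2[C@H]1[C@H](OC(=O)C(C)C)C[C@@]1(C)OC(=CC1=O)C(=C)[C@@H]2O[Si](CC)(CC)CC | intermediate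
30 | (5S,6R,7R,8R,10R)-3,10-epoxy-5-hydroxy-8-(isobutyryloxy)-1-oxogermacra-2,4(15),11(13)-trien-12,6-olide (CNP0384113.1) | C=C1C(=O)O[C@@H]2[C@H]1[C@H](OC(=O)C(C)C)C[C@@]1(C)OC(=CC1=O)C(=C)[C@@H]2O | target

**Count and risks**

Total step count: 19. Longest linear sequence: 13 steps (steps 1–8, then 15–19).

Steps most likely to fail:

1. Step 16 (bears the label). What may go wrong: after ring closure the anionic medium persists (the lithium alkoxide, or amide and acetone enolate regenerated by proton transfer). It may then add to the α-methylene lactone or to the strained ynone of a second molecule faster than the hemiketal fragments and the 5-endo-dig closure takes place, so material is lost to oligomers. Fallback with known reaction types, which separates the events and closes the furanone under neutral π-acid catalysis: it sets out from 23 and comes back at 26. The acetylide addition is run as in step 16 but quenched at −78 °C with AcOH, so that only the ten-membered ring has closed. On work-up the hemiketal loses acetone and (5S,6R,7R,8R,10R)-10-hydroxy-8-[(4-methoxybenzyl)oxy]-1-oxo-5-(triethylsilyloxy)germacra-4(15),11(13)-dien-2-yn-12,6-olide F1 is isolated. F1 is then cycloisomerised with (Ph3P)AuNTf2 (2 mol %) in toluene at 23 °C (alkyne activation, 5-endo-dig attack of the free tertiary hydroxyl, protodeauration), which should give 26.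

2. Step 15. What may go wrong: facial selectivity erodes if Felkin–Anh control at the aldehyde and the relay from C8 do not reinforce each other in the loosely organised, water-solvated indium transition state. The allylindium may also be lost by reductive 1,4-elimination of the C8 alkoxide. Fallback through a closed, anhydrous six-membered boron transition state: it sets out from 10 and comes back at 23. Acetylation of 10 (Ac2O, DMAP, pyridine) gives methyl (4R)-3-acetoxy-4-[(4-methoxybenzyl)oxy]-2-methylidene-5-[(4R)-2,2,4-trimethyl-5-oxo-1,3-dioxolan-4-yl]pentanoate F2. Copper-catalysed SN2′ borylation (CuCl cat., LiCl, KOAc, B2pin2, DMF) gives methyl (2E,4R)-4-[(4-methoxybenzyl)oxy]-2-[(4,4,5,5-tetramethyl-1,3,2-dioxaborolan-2-yl)methyl]-5-[(4R)-2,2,4-trimethyl-5-oxo-1,3-dioxolan-4-yl]pent-2-enoate F3, with the boron-bearing CH2 cis to C8. F3 and 21 are heated in toluene (Zimmerman–Traxler allylboration, syn from this geometry) and the adduct is lactonised with PPTS to 23.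

3. Step 7. What may go wrong: the amine-catalysed addition is slow, and during the long exposure to DABCO the α-alkoxy aldehyde may enolise (epimerisation at C8) or the dioxolanone may be opened. Fallback that replaces amine catalysis by a stoichiometric vinylmetal addition: it sets out from 8 and comes back at 10. Methyl propiolate is hydroaluminated with iBu2AlH and NMO in THF at 0 °C to the [α-(methoxycarbonyl)vinyl]aluminium reagent. This reagent should add to 8 within minutes at 0 °C and give 10 directly, with no new isolated compound (F0).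

Further compounds
F1 | step 16 | (5S,6R,7R,8R,10R)-10-hydroxy-8-[(4-methoxybenzyl)oxy]-1-oxo-5-(triethylsilyloxy)germacra-4(15),11(13)-dien-2-yn-12,6-olide | C=C1C(=O)O[C@@H]2[C@H]1[C@H](OCc1ccc(OC)cc1)C[C@@](C)(O)C(=O)C#CC(=C)[C@@H]2O[Si](CC)(CC)CC
F2 | step 15 | methyl (4R)-3-acetoxy-4-[(4-methoxybenzyl)oxy]-2-methylidene-5-[(4R)-2,2,4-trimethyl-5-oxo-1,3-dioxolan-4-yl]pentanoate | C=C(C(=O)OC)C(OC(C)=O)[C@H](OCc1ccc(OC)cc1)C[C@@]1(C)OC(C)(C)OC1=O
F3 | step 15 | methyl (2E,4R)-4-[(4-methoxybenzyl)oxy]-2-[(4,4,5,5-tetramethyl-1,3,2-dioxaborolan-2-yl)methyl]-5-[(4R)-2,2,4-trimethyl-5-oxo-1,3-dioxolan-4-yl]pent-2-enoate | COC(=O)/C(CB1OC(C)(C)C(C)(C)O1)=C/[C@H](OCc1ccc(OC)cc1)C[C@@]1(C)OC(C)(C)OC1=O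
F0 | step 7 | none | none
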